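## Retrosynthetic overview

1. Target 18 ⇒ sulfate 15 ⇒ alcohol 14: the C3 CH2OH is kept masked as an (E)-propenyl group until the only free hydroxyl has been O-sulfated; ozonolysis/NaBH4 and aryl-silyl cleavage come last.
2. 14 ⇒ carbinol 12: the dihydrofuran ring (the only ring made; both benzene rings are bought) closes by C2–O bond formation through a p-siloxybenzyl cation, trans to the C3 substituent.
3. 12 ⇒ allyl aryl ether 8: the C3–C3a bond and the C3 stereocentre come from an aromatic Claisen [3,3] rearrangement of an (R,E)-secondary allyl aryl ether with 1,3-chirality transfer.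
4. 8 ⇒ alkyne 4 + O-TBS-vanillin 5 (hydrozirconation/zinc alkenylation); 4 ⇒ phenol 2 + (S)-but-3-yn-2-ol 3 (Mitsunobu, inversion); 2 ⇒ dihydroconiferyl alcohol 1.

Assumption: the target is delivered in the free hydrogen sulfate form drawn (acidic final work-up; it is best stored cold or as its sodium salt), and 1, 3 (≥98% ee) and 5 are taken as catalogue compounds.

## Route

Step 1
Reactants: 1 dihydroconiferyl alcohol [4-(3-hydroxypropyl)-2-methoxyphenol]
Product: 2 4-[3-(tert-butyldimethylsilyloxy)propyl]-2-methoxyphenol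
Conditions: TBSCl (1.05 equiv), imidazole (2.2 equiv), CH2Cl2, 0 °C → rt
Reagents that add atoms: tert-butyldimethylsilyl chloride, CC(C)(C)[Si](C)(C)Cl
Why: Chemoselective silylation, because the unhindered primary alcohol reacts much faster than the ortho-methoxy, internally hydrogen-bonded phenol, which stays free for step 2.

Step 2
Reactants: 2 4-[3-(tert-butyldimethylsilyloxy)propyl]-2-methoxyphenol; 3 (S)-but-3-yn-2-ol
Product: 4 (R)-1-(but-3-yn-2-yloxy)-2-methoxy-4-[3-(tert-butyldimethylsilyloxy)propyl]benzene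
Conditions: PPh3 (1.3 equiv), DIAD (1.3 equiv), THF, 0 °C → rt
Reagents that add atoms: none
Why: Mitsunobu etherification of the phenol proceeds by SN2 with clean inversion, turning the bought (S)-carbinol into the (R)-aryl propargyl ether.

Step 3
Reactants: 4 (R)-aryl but-3-yn-2-yl ether; 5 4-(tert-butyldimethylsilyloxy)-3-methoxybenzaldehyde
Product: 8 (2E,4R)-1-[4-(tert-butyldimethylsilyloxy)-3-methoxyphenyl]-4-{2-methoxy-4-[3-(tert-butyldimethylsilyloxy)propyl]phenoxy}pent-2-en-1-ol (C1 epimers ca. 1:1), via alkenylzirconocene chloride 6 (not isolated), via alkenyl(methyl)zinc 7 (not isolated)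
Conditions: Cp2Zr(H)Cl (1.2 equiv), CH2Cl2, rt; Me2Zn (1.2 equiv), −65 °C; 5, 0 °C; aq NH4Cl
Reagents that add atoms: none
Why: syn-Hydrozirconation of the terminal alkyne gives the (E)-alkenyl metal, and Zr→Zn transmetalation followed by 1,2-addition to the aldehyde (Wipf alkenylation) gives the (E)-allylic alcohol without touching C4; the new carbinol centre is formed unselectively and is erased in step 4.

Step 4
Reactants: 8 (2E,4R)-allylic alcohol (C1 epimers)
Product: 14 3-{(2S,3S)-2-[4-(tert-butyldimethylsilyloxy)-3-methoxyphenyl]-7-methoxy-3-[(E)-prop-1-enyl]-2,3-dihydrobenzofuran-5-yl}propan-1-ol, via TMS ether 9 (not isolated), via ortho-dienone 10 (not isolated), via bis-TMS aryl ether 11 (not isolated), via hydroxyaryl carbinol 12 (not isolated), via silyl-protected dihydrobenzofuran 13 (not isolated)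
Conditions: BSA (3 equiv), PhMe, 170 °C (sealed tube), 8 h; evaporate; TsOH·H2O (0.2 equiv), MeOH–CH2Cl2 (1:3), 0 °C → rt, 2 h
Reagents that add atoms: none
Why: With the labile carbinol and the product phenol capped in situ as TMS ethers, the aromatic Claisen [3,3] rearrangement passes through a chair transition state with the C4 methyl equatorial and transfers the (R) ether centre suprafacially to the new benzylic C3 (E-propenyl retained); acid then strips the TMS groups and the primary TBS ether and closes the ring by reversible SN1 attack of the phenol on the p-siloxybenzyl cation, which places the C2 aryl trans to the C3 substituent.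

Step 5
Reactants: 14 (2S,3S)-dihydrobenzofuran propanol
Product: 15 sodium 3-{(2S,3S)-2-[4-(tert-butyldimethylsilyloxy)-3-methoxyphenyl]-7-methoxy-3-[(E)-prop-1-enyl]-2,3-dihydrobenzofuran-5-yl}propyl sulfate
Conditions: SO3·pyridine (3 equiv), pyridine, rt; aq NaHCO3
Reagents that add atoms: sulfur trioxide–pyridine complex, O=S(=O)([O-])[n+]1ccccc1; sodium hydrogen carbonate, [Na+].OC([O-])=O
Why: O-Sulfation of the only free hydroxyl, since the aryl silyl ether, the alkene and the arenes are inert to the amine–SO3 complex at rt and the sulfate monoester is isolated as its stable sodium salt.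

Step 6
Reactants: 15 sodium propyl sulfate with C3 (E)-propenyl group
Product: 18 3-[(2S,3R)-2-(4-hydroxy-3-methoxyphenyl)-3-(hydroxymethyl)-7-methoxy-2,3-dihydro-1-benzofuran-5-yl]propyl hydrogen sulfate (target), via aldehyde 16 (not isolated), via silyl-protected hydroxymethyl sulfate 17 (not isolated)
Conditions: O3, CH2Cl2–MeOH (4:1), −78 °C (Sudan Red 7B end point); NaBH4, −78 → 0 °C; 1 M NaOH, rt; 1 M HCl to pH 2, 0 °C; C18
Reagents that add atoms: ozone, [O-][O+]=O
Why: Ozonolysis cleaves the only alkene much faster than it attacks the alkoxyarenes at −78 °C, immediate borohydride reduction turns the C3 aldehyde into CH2OH before it can epimerise or β-eliminate, and hydroxide removes the aryl silyl ether while the alkyl sulfate monoester is base-stable, so neither stereocentre is touched.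

## Compound list

1 | dihydroconiferyl alcohol, 4-(3-hydroxypropyl)-2-methoxyphenol | COc1cc(CCCO)ccc1O | starting material
2 | 4-[3-(tert-butyldimethylsilyloxy)propyl]-2-methoxyphenol | COc1cc(CCCO[Si](C)(C)C(C)(C)C)ccc1O | intermediate (isolated)
3 | (S)-but-3-yn-2-ol | C#C[C@H](C)O | starting material
4 | (R)-1-(but-3-yn-2-yloxy)-2-methoxy-4-[3-(tert-butyldimethylsilyloxy)propyl]benzene | C#C[C@@H](C)Oc1ccc(CCCO[Si](C)(C)C(C)(C)C)cc1OC | intermediate (isolated)
5 | 4-(tert-butyldimethylsilyloxy)-3-methoxybenzaldehyde (O-TBS-vanillin) | COc1cc(C=O)ccc1O[Si](C)(C)C(C)(C)C | starting material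
6 | (E)-alkenylzirconocene chloride from 4, (R) at the ether carbon (Cp drawn η1) | C[C@@H](Oc1ccc(CCCO[Si](C)(C)C(C)(C)C)cc1OC)/C=C/[Zr](Cl)(C1C=CC=C1)C1C=CC=C1 | intermediate (not isolated)
7 | (E)-alkenyl(methyl)zinc, (R) at the ether carbon | C[C@@H](Oc1ccc(CCCO[Si](C)(C)C(C)(C)C)cc1OC)/C=C/[Zn]C | intermediate (not isolated)
8 | (2E,4R)-1-[4-(tert-butyldimethylsilyloxy)-3-methoxyphenyl]-4-{2-methoxy-4-[3-(tert-butyldimethylsilyloxy)propyl]phenoxy}pent-2-en-1-ol, C1 epimers | C[C@@H](Oc1ccc(CCCO[Si](C)(C)C(C)(C)C)cc1OC)/C=C/C(O)c1ccc(O[Si](C)(C)C(C)(C)C)c(OC)c1 | intermediate (isolated)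
9 | C1 O-trimethylsilyl ether of 8 | C[C@@H](Oc1ccc(CCCO[Si](C)(C)C(C)(C)C)cc1OC)/C=C/C(O[Si](C)(C)C)c1ccc(O[Si](C)(C)C(C)(C)C)c(OC)c1 | intermediate (not isolated)
10 | Claisen ortho-dienone: 2-methoxy-4-[3-(TBSO)propyl]cyclohexa-2,4-dien-1-one carrying the (S)-configured 1-[aryl(TMSO)methyl]but-2-enyl group at C6 (ring C6 unspecified) | O=C1C(OC)=CC(CCCO[Si](C)(C)C(C)(C)C)=CC1[C@H](/C=C/C)C(O[Si](C)(C)C)c1ccc(O[Si](C)(C)C(C)(C)C)c(OC)c1 | intermediate (not isolated)
11 | (2S,3E)-rearranged phenol as its aryl O-TMS and C1 O-TMS bis-silyl ether, C1 epimers | C/C=C/[C@@H](c1cc(CCCO[Si](C)(C)C(C)(C)C)cc(OC)c1O[Si](C)(C)C)C(O[Si](C)(C)C)c1ccc(O[Si](C)(C)C(C)(C)C)c(OC)c1 | intermediate (not isolated)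
12 | (2S,3E)-2-{2-hydroxy-3-methoxy-5-[3-(tert-butyldimethylsilyloxy)propyl]phenyl}-1-[4-(tert-butyldimethylsilyloxy)-3-methoxyphenyl]pent-3-en-1-ol, C1 epimers | C/C=C/[C@@H](c1cc(CCCO[Si](C)(C)C(C)(C)C)cc(OC)c1O)C(O)c1ccc(O[Si](C)(C)C(C)(C)C)c(OC)c1 | intermediate (not isolated)
13 | (2S,3S)-2-[4-(tert-butyldimethylsilyloxy)-3-methoxyphenyl]-7-methoxy-3-[(E)-prop-1-enyl]-5-[3-(tert-butyldimethylsilyloxy)propyl]-2,3-dihydrobenzofuran (trans) | COc1cc([C@H]2Oc3c(OC)cc(CCCO[Si](C)(C)C(C)(C)C)cc3[C@@H]2/C=C/C)ccc1O[Si](C)(C)C(C)(C)C | intermediate (not isolated)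
14 | 3-{(2S,3S)-2-[4-(tert-butyldimethylsilyloxy)-3-methoxyphenyl]-7-methoxy-3-[(E)-prop-1-enyl]-2,3-dihydrobenzofuran-5-yl}propan-1-ol (trans) | COc1cc([C@H]2Oc3c(OC)cc(CCCO)cc3[C@@H]2/C=C/C)ccc1O[Si](C)(C)C(C)(C)C | intermediate (isolated)
15 | sodium 3-{(2S,3S)-2-[4-(tert-butyldimethylsilyloxy)-3-methoxyphenyl]-7-methoxy-3-[(E)-prop-1-enyl]-2,3-dihydrobenzofuran-5-yl}propyl sulfate | COc1cc([C@H]2Oc3c(OC)cc(CCCOS(=O)(=O)[O-])cc3[C@@H]2/C=C/C)ccc1O[Si](C)(C)C(C)(C)C.[Na+] | intermediate (isolated)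
16 | sodium 3-{(2S,3S)-3-formyl-2-[4-(tert-butyldimethylsilyloxy)-3-methoxyphenyl]-7-methoxy-2,3-dihydrobenzofuran-5-yl}propyl sulfate | COc1cc([C@H]2Oc3c(OC)cc(CCCOS(=O)(=O)[O-])cc3[C@@H]2C=O)ccc1O[Si](C)(C)C(C)(C)C.[Na+] | intermediate (not isolated)
17 | sodium 3-{(2S,3R)-3-(hydroxymethyl)-2-[4-(tert-butyldimethylsilyloxy)-3-methoxyphenyl]-7-methoxy-2,3-dihydrobenzofuran-5-yl}propyl sulfate | COc1cc([C@H]2Oc3c(OC)cc(CCCOS(=O)(=O)[O-])cc3[C@@H]2CO)ccc1O[Si](C)(C)C(C)(C)C.[Na+] | intermediate (not isolated)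
18 | 3-[(2S,3R)-2-(4-hydroxy-3-methoxyphenyl)-3-(hydroxymethyl)-7-methoxy-2,3-dihydro-1-benzofuran-5-yl]propyl hydrogen sulfate | COc1cc([C@H]2Oc3c(OC)cc(CCCOS(=O)(=O)O)cc3[C@@H]2CO)ccc1O | target

## Step count and risks

Total step count: 6. Longest linear sequence: 6 (1 → 2 → 4 → 8 → 14 → 15 → 18).

Steps most likely to fail:

Step 4 (rearrangement and ring closure). Three things can go wrong. The secondary allyl aryl ether may ionise, which erodes the chirality transfer. A few percent of the (Z)-propenyl product, which carries the opposite C3 configuration, must be removed at 14 (AgNO3-silica). Prolonged acid can drain the benzylic cation to a stilbene by E1. The fallback sets out from 8 and comes back at 14. The carbinol is silylated (TBSOTf, 2,6-lutidine, CH2Cl2, −78 °C) to the isolable tris-silyl ether F1. This is rearranged under Lewis-acid catalysis instead of thermolysis (Eu(fod)3 10 mol %, CHCl3, 60 °C, chelation by the guaiacyl oxygens) to the rearranged phenol F2. A separate treatment of F2 with TsOH in MeOH–CH2Cl2 cleaves the benzylic and primary silyl ethers and closes the ring to 14.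

Step 3 (Zr/Zn alkenylation). The aryloxy-substituted alkenyl metal may form sluggishly, lose aryloxide, or the aldehyde may be reduced. The fallback sets out from 4 and comes back at 8. Pd-catalysed hydrostannation (Bu3SnH, cat. PdCl2(PPh3)2, THF, 0 °C) gives the (E)-alkenylstannane F3. Tin–lithium exchange (n-BuLi, THF, −78 °C) gives the alkenyllithium F4, which is added to aldehyde 5 at −78 °C to give 8.

Step 6 (ozonolysis, reduction, desilylation on a polar salt). Ozone may attack the electron-rich arenes, and aldehyde 16 can epimerise or ring-open if it is not reduced at once. The fallback sets out from 15 and comes back at 16. Dihydroxylation (cat. OsO4, NMO, acetone–H2O, rt) gives the vicinal diol F5. Glycol cleavage (NaIO4, THF–pH 7 buffer, 0 °C) gives 16, which is reduced, desilylated and acidified exactly as in step 6 to reach 18.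

## Further compounds

F1 | step 4 | C1 O-tert-butyldimethylsilyl ether of 8, (2E,4R), C1 epimers | C[C@@H](Oc1ccc(CCCO[Si](C)(C)C(C)(C)C)cc1OC)/C=C/C(O[Si](C)(C)C(C)(C)C)c1ccc(O[Si](C)(C)C(C)(C)C)c(OC)c1
F2 | step 4 | (2S,3E)-rearranged phenol with C1 O-TBS ether, C1 epimers | C/C=C/[C@@H](c1cc(CCCO[Si](C)(C)C(C)(C)C)cc(OC)c1O)C(O[Si](C)(C)C(C)(C)C)c1ccc(O[Si](C)(C)C(C)(C)C)c(OC)c1
F3 | step 3 | (E)-alkenyl(tributyl)stannane from 4, (R) at the ether carbon | C[C@@H](Oc1ccc(CCCO[Si](C)(C)C(C)(C)C)cc1OC)/C=C/[Sn](CCCC)(CCCC)CCCC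
F4 | step 3 | (E)-alkenyllithium, (R) at the ether carbon | C[C@@H](Oc1ccc(CCCO[Si](C)(C)C(C)(C)C)cc1OC)/C=C/[Li]
F5 | step 6 | sodium 3-{(2S,3R)-3-(1,2-dihydroxypropyl)-2-[4-(tert-butyldimethylsilyloxy)-3-methoxyphenyl]-7-methoxy-2,3-dihydrobenzofuran-5-yl}propyl sulfate (diol centres unspecified) | COc1cc([C@H]2Oc3c(OC)cc(CCCOS(=O)(=O)[O-])cc3[C@@H]2C(O)C(C)O)ccc1O[Si](C)(C)C(C)(C)C.[Na+]
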